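**Retrosynthetic overview** (chroman numbering: O1, C2 quaternary, C3, C4, C4a–C8a; C1' is the CH2 between C2 and the hydrindenone)
1. The dihydropyran ring is opened in one step across C4–C3 and O1–C2: hetero-Diels–Alder reaction of an ortho-quinone methide (1-oxadiene O1=C8a–C4a=C4, from 2-(hydroxymethyl)-4-methoxy-6-methylphenol) with the C2=C3 alkene of a 2-methylallyl group on C6 of the hydrindenone.
2. Enabling feature: O1 and C4 sit ortho on the arene (on C8a and C4a), so loss of water unmasks the heterodiene; C2 carries only CH3 and C1', so it is the internal carbon of a 1,1-disubstituted alkene whose terminal CH2 is C3.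
3. The alkene partner comes from a cis-3a,7a-dimethylhydrindan-5-one: C6 alkylation and hydration (2-hydroxy-2-methylpropyl arm), dehydrogenation, 1,2-addition of 2-methylallylmagnesium chloride, oxidative 1,3-transposition to the tetrasubstituted enone.
4. The hydrindanone comes from 2-methylcyclopentanone: auxiliary-controlled Michael addition (first quaternary centre), aldol ring closure, cuprate addition (second quaternary centre, cis fusion).
5. Ring order: cyclopentane (bought), six-membered carbocycle (step 2), arene (bought), dihydropyran (step 12, last step).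

Key step: step 12

Remark: the sense of induction of the acid catalyst in step 12 cannot be derived from first principles; the (R)-catalyst is assumed to give (2R), otherwise its enantiomer is used.

**Step 1**
Reactants: 1 2-methylcyclopentan-1-one (racemic); 2 (S)-1-phenylethan-1-amine; 3 but-3-en-2-one
Product: 6 (2R)-2-methyl-2-(3-oxobutyl)cyclopentan-1-one, via cyclopentylidene imine 4 (not isolated), via Michael adduct imine 5 (not isolated)
Conditions: 2, TsOH (cat.), toluene, reflux (Dean–Stark); then 3, THF, rt; then 10% aq AcOH, rt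
Reagents that add atoms: none
Why: Auxiliary-controlled Michael addition of a chiral imine through its more substituted secondary enamine tautomer (aza-ene-type transition state, attack anti to the phenyl group), which should set the quaternary centre as (R) in high enantiomeric purity (sense assigned by analogy with the 2-methylcyclohexanone case) before mild acid hydrolysis returns the amine.

**Step 2**
Reactants: 6 (2R)-2-methyl-2-(3-oxobutyl)cyclopentan-1-one
Product: 7 (7aR)-7a-methyl-1,2,3,6,7,7a-hexahydro-5H-inden-5-one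
Conditions: NaOMe, MeOH, 60 °C
Reagents that add atoms: none
Why: Intramolecular aldol condensation (ring-closing half of a Robinson annulation): the methyl ketone enolate attacks the cyclopentanone carbonyl and dehydration gives the conjugated bicyclic enone, the quaternary centre being untouched.

**Step 3**
Reactants: 7 (7aR)-7a-methyl-1,2,3,6,7,7a-hexahydro-5H-inden-5-one
Product: 8 (3aS,7aR)-3a,7a-dimethyloctahydro-5H-inden-5-one (cis ring fusion)
Conditions: Me2CuLi, Et2O, 0 °C; then H2O
Reagents that add atoms: lithium dimethylcuprate, [Li+].C[Cu-]C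
Why: Conjugate addition of a Gilman cuprate to the β,β-disubstituted enone; methyl is delivered to the ring-fusion carbon on the face that gives the cis-fused hydrindane (the trans-fused alternative with two angular methyl groups is far more strained), so the second quaternary centre is set cis to the first by substrate control.

**Step 4**
Reactants: 8 (3aS,7aR)-3a,7a-dimethyloctahydro-5H-inden-5-one; 9 3-bromo-2-methylprop-1-ene
Product: 10 (3aS,7aR)-3a,7a-dimethyl-6-(2-methylprop-2-en-1-yl)octahydro-5H-inden-5-one (C6 epimers)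
Conditions: LiN(i-Pr)2, THF, −78 °C; then 9, DMPU, −78 to −20 °C
Reagents that add atoms: none
Why: Kinetic enolate alkylation: LiN(i-Pr)2 should remove the less hindered C6 proton (C4 is neopentylic, next to quaternary C3a) and the lithium enolate is alkylated by the allylic bromide in an SN2 reaction; the C6 configuration is irrelevant because C6 becomes sp2 in step 7.

**Step 5**
Reactants: 10 (3aS,7aR)-3a,7a-dimethyl-6-(2-methylprop-2-en-1-yl)octahydro-5H-inden-5-one
Product: 11 (3aS,7aR)-6-(2-hydroxy-2-methylpropyl)-3a,7a-dimethyloctahydro-5H-inden-5-one (C6 epimers)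
Conditions: Co(acac)2 (cat.), PhSiH3, O2 (1 atm), THF, rt
Reagents that add atoms: dioxygen, O=O
Why: Mukaiyama hydration (cobalt hydride hydrogen-atom transfer to the 1,1-disubstituted alkene, capture of the tertiary radical by O2, reduction of the peroxide by the silane) should give the Markovnikov tertiary alcohol and leave the saturated ketone alone.

**Step 6**
Reactants: 11 (3aS,7aR)-6-(2-hydroxy-2-methylpropyl)-3a,7a-dimethyloctahydro-5H-inden-5-one
Product: 12 (3aS,7aR)-3a,7a-dimethyl-6-{2-methyl-2-[(triethylsilyl)oxy]propyl}octahydro-5H-inden-5-one (C6 epimers)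
Conditions: Et3SiOTf, 2,6-lutidine, CH2Cl2, −78 to 0 °C
Reagents that add atoms: triethylsilyl trifluoromethanesulfonate, CC[Si](CC)(CC)OS(=O)(=O)C(F)(F)F
Why: Silylation of the hindered tertiary alcohol with a silyl triflate protects it from the Grignard reagent of step 8 and from ionisation or cyclisation under the chromium oxidation of step 9.

**Step 7**
Reactants: 12 (3aS,7aR)-3a,7a-dimethyl-6-{2-methyl-2-[(triethylsilyl)oxy]propyl}octahydro-5H-inden-5-one
Product: 14 (3aS,7aR)-3a,7a-dimethyl-6-{2-methyl-2-[(triethylsilyl)oxy]propyl}-1,2,3,3a,4,7a-hexahydro-5H-inden-5-one, via silyl enol ether 13 (not isolated)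
Conditions: Me3SiCl, Et3N, DMF, 80 °C; then Pd(OAc)2 (1 equiv), MeCN, rt
Reagents that add atoms: none
Why: Saegusa–Ito oxidation: equilibrating silylation favours the more substituted C5=C6 silyl enol ether, and only this isomer can undergo β-hydride elimination after palladation (C3a carries no hydrogen), so the C6=C7 enone should form while any C4=C5 enol ether simply returns 12 on work-up.

**Step 8**
Reactants: 14 (3aS,7aR)-3a,7a-dimethyl-6-{2-methyl-2-[(triethylsilyl)oxy]propyl}-1,2,3,3a,4,7a-hexahydro-5H-inden-5-one; 15 (2-methylprop-2-en-1-yl)magnesium chloride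
Product: 16 (3aS,7aR)-3a,7a-dimethyl-5-(2-methylprop-2-en-1-yl)-6-{2-methyl-2-[(triethylsilyl)oxy]propyl}-2,3,3a,4,5,7a-hexahydro-1H-inden-5-ol (C5 epimers)
Conditions: 15, THF, −78 to 0 °C; then H2O
Reagents that add atoms: none
Why: 1,2-Addition of an allylic Grignard reagent to the enone carbonyl (cyclic six-membered allyl-transfer transition state, no conjugate addition); the configuration of the new carbinol carbon does not matter because it becomes sp2 in step 9.

**Step 9**
Reactants: 16 (3aS,7aR)-3a,7a-dimethyl-5-(2-methylprop-2-en-1-yl)-6-{2-methyl-2-[(triethylsilyl)oxy]propyl}-2,3,3a,4,5,7a-hexahydro-1H-inden-5-ol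
Product: 17 (3aS,7aS)-3a,7a-dimethyl-6-(2-methylprop-2-en-1-yl)-5-{2-methyl-2-[(triethylsilyl)oxy]propyl}-1,2,3,3a,7,7a-hexahydro-4H-inden-4-one
Conditions: pyridinium chlorochromate C5H5NH[CrO3Cl], NaOAc, 4 Å MS, CH2Cl2, rt
Reagents that add atoms: none
Why: Dauben–Babler oxidative 1,3-transposition: the chromate ester of the tertiary allylic alcohol undergoes a [3,3] shift to C7 and is oxidised there, giving the tetrasubstituted enone (the ring numbering changes because the new ketone takes locant 4, so the former C7a is now C3a).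

**Step 10**
Reactants: 17 (3aS,7aS)-3a,7a-dimethyl-6-(2-methylprop-2-en-1-yl)-5-{2-methyl-2-[(triethylsilyl)oxy]propyl}-1,2,3,3a,7,7a-hexahydro-4H-inden-4-one
Product: 18 (3aS,7aS)-5-(2-hydroxy-2-methylpropyl)-3a,7a-dimethyl-6-(2-methylprop-2-en-1-yl)-1,2,3,3a,7,7a-hexahydro-4H-inden-4-one
Conditions: HF·pyridine, pyridine, THF, 0 °C to rt
Reagents that add atoms: none
Why: Fluoride-mediated desilylation under buffered, non-basic conditions frees the tertiary alcohol without deprotonating the doubly allylic CH2 of the skipped dienone, which would move the alkene into conjugation.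

**Step 11**
Reactants: 19 4-methoxy-2-methylphenol
Product: 20 2-(hydroxymethyl)-4-methoxy-6-methylphenol
Conditions: 37% aq CH2O, NaOH, H2O, rt; then AcOH
Reagents that add atoms: formaldehyde, C=O
Why: Lederer–Manasse ortho-hydroxymethylation: the phenolate attacks formaldehyde at its only free ortho position (the para position carries OMe), giving the salicyl alcohol.

**Step 12**
Reactants: 18 (3aS,7aS)-5-(2-hydroxy-2-methylpropyl)-3a,7a-dimethyl-6-(2-methylprop-2-en-1-yl)-1,2,3,3a,7,7a-hexahydro-4H-inden-4-one; 20 2-(hydroxymethyl)-4-methoxy-6-methylphenol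
Product: 22 (3aS,7aS)-5-(2-hydroxy-2-methylpropyl)-6-{[(2R)-6-methoxy-2,8-dimethyl-3,4-dihydro-2H-1-benzopyran-2-yl]methyl}-3a,7a-dimethyl-1,2,3,3a,7,7a-hexahydro-4H-inden-4-one, via ortho-quinone methide 21 (not isolated)
Conditions: N-triflyl phosphoramide of (R)-3,3'-bis(2,4,6-triisopropylphenyl)-1,1'-bi-2-naphthol (10 mol %), 5 Å MS, toluene, 40 °C; 20 (2 equiv) added slowly
Reagents that add atoms: none
Why: Proposed new method: the chiral Brønsted acid dehydrates 20 to ortho-quinone methide 21 and holds it hydrogen-bonded in its chiral pocket, where the C2=C3 alkene of 18 adds in an asynchronous inverse-electron-demand hetero-Diels–Alder reaction, C3 bonding to the exocyclic methylene C4 slightly ahead of O1 bonding to the developing tertiary cationic centre C2. The closest known reaction types are the thermal [4+2] cycloaddition of ortho-quinone methides with unactivated 1,1-disubstituted alkenes and the chiral phosphoric acid or N-triflyl phosphoramide catalysed asymmetric [4+2] cycloadditions of ortho-quinone methides with styrenes, enol ethers and tethered unactivated alkenes; what is new is catalyst control with an untethered 1,1-dialkyl alkene. The dihydropyran ring closes in the [4+2] mode through the C4–C3 and O1–C2 bonds, and rearomatisation of the arene drives it. Regioselectivity (O1 to the more substituted alkene carbon) follows from the polarisation of heterodiene and alkene, and chemoselectivity is secured because the only other alkene of 18 is the tetrasubstituted, electron-poor enone. The one new stereocentre, C2, lies five bonds from the nearest ring stereocentre, so the substrate exerts no bias and the catalyst alone must set it. The catalyst is expected to shield one face of the planar quinone methide, while the free tertiary hydroxyl of the C5 side chain of 18 hydrogen-bonds to the phosphoryl oxygen and so fixes which alkene substituent (CH2–hydrindenyl, not CH3) points towards the catalyst; the two elements together define (2R).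

**Compound list**
1 | 2-methylcyclopentan-1-one (racemic) | CC1CCCC1=O | starting material
2 | (S)-1-phenylethan-1-amine | C[C@H](N)c1ccccc1 | starting material
3 | but-3-en-2-one | CC(=O)C=C | starting material
4 | (1S)-N-(2-methylcyclopentylidene)-1-phenylethan-1-amine (C2 epimers, equilibrating through the enamine) | C[C@H](N=C1CCCC1C)c1ccccc1 | intermediate
5 | 4-[(1R)-1-methyl-2-{[(1S)-1-phenylethyl]imino}cyclopentyl]butan-2-one | C[C@H](N=C1CCC[C@]1(C)CCC(C)=O)c1ccccc1 | intermediate
6 | (2R)-2-methyl-2-(3-oxobutyl)cyclopentan-1-one | CC(=O)CC[C@@]1(C)CCCC1=O | intermediate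
7 | (7aR)-7a-methyl-1,2,3,6,7,7a-hexahydro-5H-inden-5-one | O=C1CC[C@@]2(C)CCCC2=C1 | intermediate
8 | (3aS,7aR)-3a,7a-dimethyloctahydro-5H-inden-5-one (cis-fused, methyl groups cis) | O=C1CC[C@@]2(C)CCC[C@@]2(C)C1 | intermediate
9 | 3-bromo-2-methylprop-1-ene | CC(=C)CBr | starting material
10 | (3aS,7aR)-3a,7a-dimethyl-6-(2-methylprop-2-en-1-yl)octahydro-5H-inden-5-one (C6 epimers) | O=C1C(CC(C)=C)C[C@@]2(C)CCC[C@@]2(C)C1 | intermediate
11 | (3aS,7aR)-6-(2-hydroxy-2-methylpropyl)-3a,7a-dimethyloctahydro-5H-inden-5-one (C6 epimers) | O=C1C(CC(C)(C)O)C[C@@]2(C)CCC[C@@]2(C)C1 | intermediate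
12 | (3aS,7aR)-3a,7a-dimethyl-6-{2-methyl-2-[(triethylsilyl)oxy]propyl}octahydro-5H-inden-5-one (C6 epimers) | O=C1C(CC(C)(C)O[Si](CC)(CC)CC)C[C@@]2(C)CCC[C@@]2(C)C1 | intermediate
13 | (3aS,7aR)-3a,7a-dimethyl-6-{2-methyl-2-[(triethylsilyl)oxy]propyl}-5-[(trimethylsilyl)oxy]-2,3,3a,4,7,7a-hexahydro-1H-indene | C[Si](C)(C)OC1=C(CC(C)(C)O[Si](CC)(CC)CC)C[C@@]2(C)CCC[C@@]2(C)C1 | intermediate
14 | (3aS,7aR)-3a,7a-dimethyl-6-{2-methyl-2-[(triethylsilyl)oxy]propyl}-1,2,3,3a,4,7a-hexahydro-5H-inden-5-one | O=C1C(CC(C)(C)O[Si](CC)(CC)CC)=C[C@@]2(C)CCC[C@@]2(C)C1 | intermediate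
15 | (2-methylprop-2-en-1-yl)magnesium chloride | CC(=C)C[Mg]Cl | starting material
16 | (3aS,7aR)-3a,7a-dimethyl-5-(2-methylprop-2-en-1-yl)-6-{2-methyl-2-[(triethylsilyl)oxy]propyl}-2,3,3a,4,5,7a-hexahydro-1H-inden-5-ol (C5 epimers) | CC(=C)CC1(O)C(CC(C)(C)O[Si](CC)(CC)CC)=C[C@@]2(C)CCC[C@@]2(C)C1 | intermediate
17 | (3aS,7aS)-3a,7a-dimethyl-6-(2-methylprop-2-en-1-yl)-5-{2-methyl-2-[(triethylsilyl)oxy]propyl}-1,2,3,3a,7,7a-hexahydro-4H-inden-4-one | CC(=C)CC1=C(CC(C)(C)O[Si](CC)(CC)CC)C(=O)[C@@]2(C)CCC[C@@]2(C)C1 | intermediate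
18 | (3aS,7aS)-5-(2-hydroxy-2-methylpropyl)-3a,7a-dimethyl-6-(2-methylprop-2-en-1-yl)-1,2,3,3a,7,7a-hexahydro-4H-inden-4-one | CC(=C)CC1=C(CC(C)(C)O)C(=O)[C@@]2(C)CCC[C@@]2(C)C1 | intermediate
19 | 4-methoxy-2-methylphenol | COc1ccc(O)c(C)c1 | starting material
20 | 2-(hydroxymethyl)-4-methoxy-6-methylphenol | COc1cc(C)c(O)c(CO)c1 | intermediate
21 | 4-methoxy-2-methyl-6-methylidenecyclohexa-2,4-dien-1-one | O=C1C(C)=CC(OC)=CC1=C | intermediate
22 | (3aS,7aS)-5-(2-hydroxy-2-methylpropyl)-6-{[(2R)-6-methoxy-2,8-dimethyl-3,4-dihydro-2H-1-benzopyran-2-yl]methyl}-3a,7a-dimethyl-1,2,3,3a,7,7a-hexahydro-4H-inden-4-one | COc1cc(C)c2c(c1)CC[C@](C)(CC1=C(CC(C)(C)O)C(=O)[C@@]3(C)CCC[C@@]3(C)C1)O2 | target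

**Totals:** 12 steps; longest linear sequence 11 steps (steps 1–10 and 12).

**Steps most likely to fail**

Step 12. Catalyst control at C2 may be weak, so that both C2 epimers form, or 21 may oligomerise faster than the hindered alkene traps it. The fallback uses known chemistry only, sets out from 20 and 14 and returns at 22; the chroman stereocentre is made before the fragments are joined. Thermal cycloaddition of 21 (from 20, 170 °C, sealed tube) with excess 2-methylidenepropane-1,3-diyl diacetate closes the same C4–C3 bond and should give achiral (6-methoxy-8-methyl-3,4-dihydro-2H-1-benzopyran-2,2-diyl)dimethanediyl diacetate F1. K2CO3 in MeOH gives (6-methoxy-8-methyl-3,4-dihydro-2H-1-benzopyran-2,2-diyl)dimethanol F2. Lipase-catalysed monoacetylation (Candida antarctica lipase B, vinyl acetate) desymmetrises the enantiotopic hydroxymethyl groups to [(2S)-2-(hydroxymethyl)-6-methoxy-8-methyl-3,4-dihydro-2H-1-benzopyran-2-yl]methyl acetate F3; if the enzyme prefers the other arm, enzymatic hydrolysis of F1 gives the needed enantiomer. TsCl in pyridine gives [(2R)-6-methoxy-8-methyl-2-{[(4-methylbenzenesulfonyl)oxy]methyl}-3,4-dihydro-2H-1-benzopyran-2-yl]methyl acetate F4. LiEt3BH reduces CH2OTs to CH3 and cleaves the acetate, giving [(2R)-6-methoxy-2,8-dimethyl-3,4-dihydro-2H-1-benzopyran-2-yl]methanol F5, and I2, PPh3 and imidazole give (2R)-2-(iodomethyl)-6-methoxy-2,8-dimethyl-3,4-dihydro-2H-1-benzopyran F6. In parallel, enone 14 is epoxidised (H2O2, NaOH, MeOH) to (3aS,7aS)-6,7-epoxy-3a,7a-dimethyl-6-{2-methyl-2-[(triethylsilyl)oxy]propyl}octahydro-5H-inden-5-one F7. Isomerisation with Pd(PPh3)4 and 1,2-bis(diphenylphosphino)ethane gives (3aS,7aS)-3a,7a-dimethyl-5-{2-methyl-2-[(triethylsilyl)oxy]propyl}hexahydro-1H-indene-4,6(2H,5H)-dione F8. O-Sulfonylation at the less hindered C6 oxygen (Tf2O, 2,6-lutidine) gives (3aS,7aS)-3a,7a-dimethyl-5-{2-methyl-2-[(triethylsilyl)oxy]propyl}-4-oxo-2,3,3a,4,7,7a-hexahydro-1H-inden-6-yl trifluoromethanesulfonate F9. Nickel-catalysed reductive cross-electrophile coupling of F6 with F9 (NiBr2·glyme, 4,4'-di-tert-butyl-2,2'-bipyridine, Mn, DMA) gives (3aS,7aS)-6-{[(2R)-6-methoxy-2,8-dimethyl-3,4-dihydro-2H-1-benzopyran-2-yl]methyl}-3a,7a-dimethyl-5-{2-methyl-2-[(triethylsilyl)oxy]propyl}-1,2,3,3a,7,7a-hexahydro-4H-inden-4-one F10, and HF·pyridine gives 22.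

Step 9. The hindered tertiary allylic chromate ester may ionise and dehydrate to dienes, or the silyl ether may be lost under the acidic chromium reagent. The fallback sets out from 16 and returns at 17. Redox-neutral 1,3-transposition of the allylic alcohol with catalytic Ph3SiOReO3 (Et2O, 0 °C) should give the secondary allylic alcohol (3aS,7aS)-3a,7a-dimethyl-6-(2-methylprop-2-en-1-yl)-5-{2-methyl-2-[(triethylsilyl)oxy]propyl}-2,3,3a,4,7,7a-hexahydro-1H-inden-4-ol F11, which already has the tetrasubstituted alkene in place. Neutral oxidation with Dess–Martin periodinane (NaHCO3, CH2Cl2) then gives 17.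

Step 7. Enol silylation may go mainly towards C4 (unproductive), and the palladium enolate may eliminate towards the side chain, giving the exocyclic enone. The fallback sets out from 8 and returns at 14; the unsaturation is introduced first, where it can only form between C6 and C7. 2-Iodoxybenzoic acid (DMSO, 70 °C) gives (3aS,7aR)-3a,7a-dimethyl-1,2,3,3a,4,7a-hexahydro-5H-inden-5-one F12, and I2 in pyridine gives (3aS,7aR)-6-iodo-3a,7a-dimethyl-1,2,3,3a,4,7a-hexahydro-5H-inden-5-one F13. Stille coupling with tributyl(2-methylprop-2-en-1-yl)stannane (Pd2(dba)3, AsPh3, DMF) gives (3aS,7aR)-3a,7a-dimethyl-6-(2-methylprop-2-en-1-yl)-1,2,3,3a,4,7a-hexahydro-5H-inden-5-one F14. Mukaiyama hydration as in step 5 gives (3aS,7aR)-6-(2-hydroxy-2-methylpropyl)-3a,7a-dimethyl-1,2,3,3a,4,7a-hexahydro-5H-inden-5-one F15, and Et3SiOTf with 2,6-lutidine gives 14.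

**Further compounds**
F1 | step 12 | (6-methoxy-8-methyl-3,4-dihydro-2H-1-benzopyran-2,2-diyl)dimethanediyl diacetate | COc1cc(C)c2c(c1)CCC(COC(C)=O)(COC(C)=O)O2
F2 | step 12 | (6-methoxy-8-methyl-3,4-dihydro-2H-1-benzopyran-2,2-diyl)dimethanol | COc1cc(C)c2c(c1)CCC(CO)(CO)O2
F3 | step 12 | [(2S)-2-(hydroxymethyl)-6-methoxy-8-methyl-3,4-dihydro-2H-1-benzopyran-2-yl]methyl acetate | COc1cc(C)c2c(c1)CC[C@](CO)(COC(C)=O)O2
F4 | step 12 | [(2R)-6-methoxy-8-methyl-2-{[(4-methylbenzenesulfonyl)oxy]methyl}-3,4-dihydro-2H-1-benzopyran-2-yl]methyl acetate | COc1cc(C)c2c(c1)CC[C@](COS(=O)(=O)c1ccc(C)cc1)(COC(C)=O)O2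
F5 | step 12 | [(2R)-6-methoxy-2,8-dimethyl-3,4-dihydro-2H-1-benzopyran-2-yl]methanol | COc1cc(C)c2c(c1)CC[C@](C)(CO)O2
F6 | step 12 | (2R)-2-(iodomethyl)-6-methoxy-2,8-dimethyl-3,4-dihydro-2H-1-benzopyran | COc1cc(C)c2c(c1)CC[C@](C)(CI)O2
F7 | step 12 | (3aS,7aS)-6,7-epoxy-3a,7a-dimethyl-6-{2-methyl-2-[(triethylsilyl)oxy]propyl}octahydro-5H-inden-5-one (epoxide face not assigned) | O=C1C2(CC(C)(C)O[Si](CC)(CC)CC)OC2[C@@]3(C)CCC[C@@]3(C)C1
F8 | step 12 | (3aS,7aS)-3a,7a-dimethyl-5-{2-methyl-2-[(triethylsilyl)oxy]propyl}hexahydro-1H-indene-4,6(2H,5H)-dione | O=C1C(CC(C)(C)O[Si](CC)(CC)CC)C(=O)[C@@]2(C)CCC[C@@]2(C)C1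
F9 | step 12 | (3aS,7aS)-3a,7a-dimethyl-5-{2-methyl-2-[(triethylsilyl)oxy]propyl}-4-oxo-2,3,3a,4,7,7a-hexahydro-1H-inden-6-yl trifluoromethanesulfonate | FC(F)(F)S(=O)(=O)OC1=C(CC(C)(C)O[Si](CC)(CC)CC)C(=O)[C@@]2(C)CCC[C@@]2(C)C1
F10 | step 12 | (3aS,7aS)-6-{[(2R)-6-methoxy-2,8-dimethyl-3,4-dihydro-2H-1-benzopyran-2-yl]methyl}-3a,7a-dimethyl-5-{2-methyl-2-[(triethylsilyl)oxy]propyl}-1,2,3,3a,7,7a-hexahydro-4H-inden-4-one | COc1cc(C)c2c(c1)CC[C@](C)(CC1=C(CC(C)(C)O[Si](CC)(CC)CC)C(=O)[C@@]3(C)CCC[C@@]3(C)C1)O2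
F11 | step 9 | (3aS,7aS)-3a,7a-dimethyl-6-(2-methylprop-2-en-1-yl)-5-{2-methyl-2-[(triethylsilyl)oxy]propyl}-2,3,3a,4,7,7a-hexahydro-1H-inden-4-ol (C4 epimers) | CC(=C)CC1=C(CC(C)(C)O[Si](CC)(CC)CC)C(O)[C@@]2(C)CCC[C@@]2(C)C1
F12 | step 7 | (3aS,7aR)-3a,7a-dimethyl-1,2,3,3a,4,7a-hexahydro-5H-inden-5-one | O=C1C=C[C@@]2(C)CCC[C@@]2(C)C1
F13 | step 7 | (3aS,7aR)-6-iodo-3a,7a-dimethyl-1,2,3,3a,4,7a-hexahydro-5H-inden-5-one | O=C1C(I)=C[C@@]2(C)CCC[C@@]2(C)C1
F14 | step 7 | (3aS,7aR)-3a,7a-dimethyl-6-(2-methylprop-2-en-1-yl)-1,2,3,3a,4,7a-hexahydro-5H-inden-5-one | O=C1C(CC(C)=C)=C[C@@]2(C)CCC[C@@]2(C)C1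
F15 | step 7 | (3aS,7aR)-6-(2-hydroxy-2-methylpropyl)-3a,7a-dimethyl-1,2,3,3a,4,7a-hexahydro-5H-inden-5-one | O=C1C(CC(C)(C)O)=C[C@@]2(C)CCC[C@@]2(C)C1
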